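Ring A (C1 = CMe2, C3 = CHOH, C5 = C(Me)OH, C6 = C(OH) bearing the C7=C8 vinyl link) is disconnected across C1–C6 and C4–C5 into two acyclic C6 units. The key step, a one-pot ZnCl2-mediated Michael/aldol (Robinson-type) annulation of mesityl oxide (C1–C4) with ethyl acetoacetate (C5, C6, C7), forms both bonds; it exploits the 1,3-dioxygenation C3/C5 (aldol retron for C4–C5) and the position of quaternary C1 β to the C3 carbonyl and next to the doubly activated C6 (Michael retron for C1–C6). Sharpless epoxidation, inverting epoxide hydrolysis at C5 and directed reduction then set the triol; a Stille coupling joins it to a bromobutenolide polyene built from actinol.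

Key step: step 1

Remark: ring A atoms are numbered C1 (CMe2), C2, C3 (CHOH), C4, C5 (C(Me)OH), C6, with C7 and C8 the two vinyl carbons; (4R,6R)-4-hydroxy-2,2,6-trimethylcyclohexanone ((−)-actinol) and (E)-3-methylpent-2-en-4-yn-1-ol are taken as purchasable.

Step 1
Reactants: 1 mesityl oxide (4-methylpent-3-en-2-one); 2 ethyl acetoacetate
Product: 5 ethyl 2,6,6-trimethyl-4-oxocyclohex-2-ene-1-carboxylate (racemic), via Michael adduct 3 (not isolated), via ring ketol 4 (not isolated)
Conditions: ZnCl2 (anhydrous), toluene/heptane, reflux, Dean–Stark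
Reagents that add atoms: none
Why: Lewis-acid Michael/aldol (Robinson-type) annulation, whose closest known relative is the classical isophorone-ester synthesis from an enone and a β-keto ester: the zinc-chelated enol of 2 adds 1,4 to ZnCl2-activated 1 and forms C1–C6 at the gem-dimethyl carbon (adduct 3), the methyl ketone of 3 enolises toward C4 and closes onto the chelation-activated acetoacetate carbonyl C5 (ketol 4), and azeotropic dehydration gives enone 5 and pulls the reversible conjugate addition forward. The ring is closed by a 6-(enolendo)-exo-trig aldol addition. The only stereocentre of 5 (C6) is formed racemic on purpose, because it becomes trigonal in step 2 and all absolute stereochemistry is introduced later on an achiral intermediate. The step needs site-selectivity in the aldol (C4 onto C5, not the acetyl methyl onto C3); the non-basic Lewis-acid medium should secure it, since the β-keto ester ketone is there the activated electrophile, whereas alkoxide bases are avoided because the deprotonated β-keto ester is no longer an aldol acceptor and cyclisation could take the other course. Moderate conversion is acceptable because both partners are bulk chemicals.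

Step 2
Reactants: 5 ethyl 2,6,6-trimethyl-4-oxocyclohex-2-ene-1-carboxylate
Product: 6 ethyl 7,9,9-trimethyl-1,4-dioxaspiro[4.5]dec-7-ene-8-carboxylate
Conditions: HOCH2CH2OH, p-TsOH (cat.), toluene, reflux, Dean–Stark
Reagents that add atoms: ethylene glycol, OCCO
Why: Acid-catalysed ketalisation of a cyclohexenone runs through the dienol ether and should leave the double bond β,γ to the ketal, here in the tetrasubstituted C5=C6 position conjugated with the ester, which erases the C6 stereocentre and makes 6 achiral.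

Step 3
Reactants: 6 ethyl 7,9,9-trimethyl-1,4-dioxaspiro[4.5]dec-7-ene-8-carboxylate
Product: 7 (7,9,9-trimethyl-1,4-dioxaspiro[4.5]dec-7-en-8-yl)methanol
Conditions: LiAlH4, Et2O, 0 °C to rt
Reagents that add atoms: none
Why: Hydride reduction of the hindered, twisted ester should give the primary allylic alcohol, the ketal and the tetrasubstituted alkene being inert to LiAlH4.

Step 4
Reactants: 7 (7,9,9-trimethyl-1,4-dioxaspiro[4.5]dec-7-en-8-yl)methanol
Product: 8 {(1'S,6'S)-1',5',5'-trimethylspiro[1,3-dioxolane-2,3'-[7]oxabicyclo[4.1.0]heptan]-6'-yl}methanol, the (5S,6S)-epoxy alcohol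
Conditions: Ti(OiPr)4, L-(+)-diethyl tartrate, t-BuOOH, 4 Å MS, CH2Cl2, −20 °C
Reagents that add atoms: tert-butyl hydroperoxide, CC(C)(C)OO
Why: Sharpless asymmetric epoxidation of an achiral primary allylic alcohol is reagent-controlled, and L-(+)-tartrate should deliver oxygen to the face that gives the (S)-configured carbinol-bearing epoxide carbon (as in the (2S)-epoxy alcohols from simple allylic alcohols), which fixes the final C6–O bond and the absolute configuration of ring A.

Step 5
Reactants: 8 the (5S,6S)-epoxy alcohol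
Product: 9 (1'S,6'R)-1',5',5'-trimethylspiro[1,3-dioxolane-2,3'-[7]oxabicyclo[4.1.0]heptane]-6'-carbaldehyde (same spatial arrangement as 8)
Conditions: Dess–Martin periodinane, NaHCO3, CH2Cl2, 0 °C to rt
Reagents that add atoms: none
Why: Buffered Dess–Martin oxidation of the neopentyl-type primary alcohol should give the epoxy aldehyde, which has no α-hydrogen and cannot epimerise.

Step 6
Reactants: 9 the epoxy aldehyde
Product: 10 (1'S,6'S)-6'-ethynyl-1',5',5'-trimethylspiro[1,3-dioxolane-2,3'-[7]oxabicyclo[4.1.0]heptane]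
Conditions: dimethyl (1-diazo-2-oxopropyl)phosphonate, K2CO3, MeOH, 0 °C to rt
Reagents that add atoms: dimethyl (1-diazo-2-oxopropyl)phosphonate (Ohira–Bestmann reagent), COP(=O)(OC)C(=[N+]=[N-])C(C)=O
Why: Ohira–Bestmann (Seyferth–Gilbert) homologation converts the non-enolisable aldehyde into the terminal alkyne (C8) under mildly basic conditions that should leave epoxide and ketal intact.

Step 7
Reactants: 10 the epoxy alkyne ketal
Product: 11 (3R,4S)-4-ethynyl-3,4-dihydroxy-3,5,5-trimethylcyclohexan-1-one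
Conditions: HClO4 (0.5 M aq.), THF, 0 °C to rt
Reagents that add atoms: water, O
Why: Acid-catalysed epoxide hydrolysis should occur by backside attack of water at C5 (trans-diaxial opening, Fürst–Plattner rule), C6 being deactivated by the alkynyl group and shielded by quaternary C1, which inverts C5 to (R) and gives the 5,6-trans diol while the dioxolane is cleaved in the same pot; acid-catalysed enolisation of the freed ketone is slow next to epoxide hydrolysis, so β-elimination of the C5 oxygen should not compete.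

Step 8
Reactants: 11 (3R,4S)-4-ethynyl-3,4-dihydroxy-3,5,5-trimethylcyclohexan-1-one
Product: 12 (1S,2R,4S)-1-ethynyl-2,6,6-trimethylcyclohexane-1,2,4-triol
Conditions: Me4NBH(OAc)3, MeCN/AcOH, −20 °C
Reagents that add atoms: none
Why: Evans–Saksena hydroxyl-directed reduction: the axial C5 hydroxyl exchanges onto boron and delivers hydride to the same face of the C3 carbonyl, which should give the 1,3-anti diol with the new equatorial (3S)-hydroxyl, under acidic conditions that avoid retro-aldol cleavage.

Step 9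
Reactants: 12 (1S,2R,4S)-1-ethynyl-2,6,6-trimethylcyclohexane-1,2,4-triol
Product: 13 (1R,2R,4S)-2,6,6-trimethyl-1-[(E)-2-(tributylstannyl)ethenyl]cyclohexane-1,2,4-triol
Conditions: Bu3SnH, PdCl2(PPh3)2 (cat.), THF, 0 °C
Reagents that add atoms: tributyltin hydride, CCCC[SnH](CCCC)CCCC
Why: Pd-catalysed syn-hydrostannation of the terminal alkyne should place tin on the terminal carbon, away from the fully substituted carbinol, and give the (E)-alkenylstannane with the free hydroxyls tolerated.

Step 10
Reactants: 14 (4R,6R)-4-hydroxy-2,2,6-trimethylcyclohexan-1-one ((−)-actinol)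
Product: 15 (4R,6R)-4-[(tert-butyldimethylsilyl)oxy]-2,2,6-trimethylcyclohexan-1-one
Conditions: TBSCl, imidazole, DMF, rt
Reagents that add atoms: tert-butyldimethylsilyl chloride, CC(C)(C)[Si](C)(C)Cl
Why: Standard silylation of the secondary alcohol protects it for the enolate chemistry that follows.

Step 11
Reactants: 15 the silyl ether of actinol
Product: 16 (4R)-4-[(tert-butyldimethylsilyl)oxy]-2,6,6-trimethylcyclohex-1-en-1-yl trifluoromethanesulfonate
Conditions: LiN(iPr)2, THF, −78 °C; PhNTf2, −78 °C to rt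
Reagents that add atoms: N-phenylbis(trifluoromethanesulfonimide), O=S(=O)(N(c1ccccc1)S(=O)(=O)C(F)(F)F)C(F)(F)F
Why: Deprotonation at the only enolisable α-carbon gives the tetrasubstituted enolate, which is trapped on oxygen as the enol triflate, removing the methyl-bearing stereocentre and leaving the carbinol centre untouched.

Step 12
Reactants: 16 the enol triflate; 17 (E)-3-methylpent-2-en-4-yn-1-ol
Product: 18 (2E)-5-{(4R)-4-[(tert-butyldimethylsilyl)oxy]-2,6,6-trimethylcyclohex-1-en-1-yl}-3-methylpent-2-en-4-yn-1-ol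
Conditions: Pd(PPh3)4 (cat.), CuI (cat.), iPr2NH, DMF, rt
Reagents that add atoms: none
Why: Sonogashira coupling of the vinyl triflate with the terminal alkyne should form the ring–alkyne bond without touching the E double bond or the free primary alcohol.

Step 13
Reactants: 18 the ring B enynol
Product: 19 tert-butyl{[(1R)-4-[(3E)-5-bromo-3-methylpent-3-en-1-yn-1-yl]-3,5,5-trimethylcyclohex-3-en-1-yl]oxy}dimethylsilane
Conditions: CBr4, PPh3, CH2Cl2, 0 °C
Reagents that add atoms: carbon tetrabromide, BrC(Br)(Br)Br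
Why: Appel bromination replaces the primary allylic hydroxyl by SN2 under neutral conditions, so the silyl ether and the enyne geometry should survive.

Step 14
Reactants: 19 the allylic bromide
Product: 20 diethyl [(2E)-5-{(4R)-4-[(tert-butyldimethylsilyl)oxy]-2,6,6-trimethylcyclohex-1-en-1-yl}-3-methylpent-2-en-4-yn-1-yl]phosphonate
Conditions: P(OEt)3, toluene, 100 °C
Reagents that add atoms: triethyl phosphite, CCOP(OCC)OCC
Why: Michaelis–Arbuzov reaction of the primary allylic bromide should give the allylic phosphonate.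

Step 15
Reactants: 17 (E)-3-methylpent-2-en-4-yn-1-ol
Product: 21 (E)-3-methylpent-2-en-4-ynal
Conditions: MnO2, CH2Cl2, rt
Reagents that add atoms: none
Why: MnO2 oxidises the allylic alcohol chemoselectively to the enal without touching the alkyne or the E double bond.

Step 16
Reactants: 21 (E)-3-methylpent-2-en-4-ynal
Product: 22 (2E,4E)-5-methylhepta-2,4-dien-6-ynal
Conditions: Ph3P=CHCHO (1.0 equiv), toluene, 60 °C
Reagents that add atoms: (triphenylphosphoranylidene)acetaldehyde, O=CC=P(c1ccccc1)(c1ccccc1)c1ccccc1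
Why: Wittig reaction with the stabilised formyl ylide is E-selective and extends the enal by two carbons, the ylide being kept limiting because the more conjugated product is only somewhat less electrophilic.

Step 17
Reactants: 20 the ring B phosphonate; 22 (2E,4E)-5-methylhepta-2,4-dien-6-ynal
Product: 23 tert-butyl(dimethyl){[(1R)-3,5,5-trimethyl-4-[(3E,5E,7E,9E)-3,10-dimethyldodeca-3,5,7,9-tetraene-1,11-diyn-1-yl]cyclohex-3-en-1-yl]oxy}silane
Conditions: NaN(SiMe3)2, THF, −78 °C; then 22, −78 to 0 °C, dark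
Reagents that add atoms: none
Why: Horner–Wadsworth–Emmons olefination of the allylic phosphonate anion with the dienal should form the new disubstituted double bond with E selectivity at low temperature, the terminal alkyne of 22 being less acidic than the stabilised phosphonate.

Step 18
Reactants: 23 the silyl-protected tetraene-diyne
Product: 24 (1R)-3,5,5-trimethyl-4-[(3E,5E,7E,9E)-3,10-dimethyldodeca-3,5,7,9-tetraene-1,11-diyn-1-yl]cyclohex-3-en-1-ol
Conditions: Bu4NF, AcOH, THF, 0 °C to rt, dark
Reagents that add atoms: none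
Why: Fluoride cleaves the silyl ether, and buffering with acetic acid should protect the polyenyne from base.

Step 19
Reactants: 25 propiolic acid
Product: 26 (E)-2,3-dibromoprop-2-enoic acid
Conditions: Br2, CH2Cl2, 0 °C, dark
Reagents that add atoms: bromine, BrBr
Why: Anti-addition of bromine to the alkyne should give the (E)-dibromide, in which the β-bromine is cis to the carboxyl group.

Step 20
Reactants: 24 the terminal alkyne; 26 (E)-2,3-dibromoprop-2-enoic acid
Product: 28 (5Z)-3-bromo-5-[(2E,4E,6E,8E)-11-[(4R)-4-hydroxy-2,6,6-trimethylcyclohex-1-en-1-yl]-2,9-dimethylundeca-2,4,6,8-tetraen-10-yn-1-ylidene]furan-2(5H)-one, via bromo enynoic acid 27 (not isolated)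
Conditions: Pd(PPh3)4 (cat.), CuI (cat.), Et3N, MeCN, rt, dark, slow addition of 24 to excess 26
Reagents that add atoms: none
Why: Tandem Sonogashira coupling/lactonisation: oxidative addition should occur at the more electrophilic β-C–Br bond, and the cis carboxylate of 27 then adds anti across the activated alkyne in a 5-exo-dig mode to give the (Z)-ylidene butenolide with the α-bromine intact.

Step 21
Reactants: 13 the ring A alkenylstannane; 28 the bromobutenolide
Product: 29 (5Z)-3-{(E)-2-[(1R,2R,4S)-1,2,4-trihydroxy-2,6,6-trimethylcyclohexyl]ethenyl}-5-[(2E,4E,6E,8E)-11-[(4R)-4-hydroxy-2,6,6-trimethylcyclohex-1-en-1-yl]-2,9-dimethylundeca-2,4,6,8-tetraen-10-yn-1-ylidene]furan-2(5H)-one (CNP0163979.1)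
Conditions: Pd2(dba)3 (cat.), AsPh3, NMP, rt, dark
Reagents that add atoms: none
Why: Stille coupling of the α-bromobutenolide with the (E)-alkenylstannane proceeds with retention of both alkene geometries under neutral conditions that should tolerate the free hydroxyls, the polyene and the base-sensitive lactone.

Compound list
1 | mesityl oxide (4-methylpent-3-en-2-one) | CC(C)=CC(C)=O | starting material
2 | ethyl acetoacetate | CCOC(=O)CC(C)=O | starting material
3 | ethyl 2-acetyl-3,3-dimethyl-5-oxohexanoate (Michael adduct, racemic) | CCOC(=O)C(C(C)=O)C(C)(C)CC(C)=O | intermediate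
4 | ethyl 2-hydroxy-2,6,6-trimethyl-4-oxocyclohexane-1-carboxylate (ring ketol, stereoisomer mixture) | CCOC(=O)C1C(C)(C)CC(=O)CC1(C)O | intermediate
5 | ethyl 2,6,6-trimethyl-4-oxocyclohex-2-ene-1-carboxylate (racemic) | CCOC(=O)C1C(C)=CC(=O)CC1(C)C | intermediate
6 | ethyl 7,9,9-trimethyl-1,4-dioxaspiro[4.5]dec-7-ene-8-carboxylate | CCOC(=O)C1=C(C)CC2(OCCO2)CC1(C)C | intermediate
7 | (7,9,9-trimethyl-1,4-dioxaspiro[4.5]dec-7-en-8-yl)methanol | OCC1=C(C)CC2(OCCO2)CC1(C)C | intermediate
8 | {(1'S,6'S)-1',5',5'-trimethylspiro[1,3-dioxolane-2,3'-[7]oxabicyclo[4.1.0]heptan]-6'-yl}methanol | OC[C@]12O[C@@]1(C)CC3(OCCO3)CC2(C)C | intermediate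
9 | (1'S,6'R)-1',5',5'-trimethylspiro[1,3-dioxolane-2,3'-[7]oxabicyclo[4.1.0]heptane]-6'-carbaldehyde | O=C[C@]12O[C@@]1(C)CC3(OCCO3)CC2(C)C | intermediate
10 | (1'S,6'S)-6'-ethynyl-1',5',5'-trimethylspiro[1,3-dioxolane-2,3'-[7]oxabicyclo[4.1.0]heptane] | C#C[C@]12O[C@@]1(C)CC3(OCCO3)CC2(C)C | intermediate
11 | (3R,4S)-4-ethynyl-3,4-dihydroxy-3,5,5-trimethylcyclohexan-1-one | C#C[C@@]1(O)C(C)(C)CC(=O)C[C@@]1(C)O | intermediate
12 | (1S,2R,4S)-1-ethynyl-2,6,6-trimethylcyclohexane-1,2,4-triol | C#C[C@@]1(O)C(C)(C)C[C@H](O)C[C@@]1(C)O | intermediate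
13 | (1R,2R,4S)-2,6,6-trimethyl-1-[(E)-2-(tributylstannyl)ethenyl]cyclohexane-1,2,4-triol | CCCC[Sn](CCCC)(CCCC)/C=C/[C@@]1(O)C(C)(C)C[C@H](O)C[C@@]1(C)O | intermediate
14 | (4R,6R)-4-hydroxy-2,2,6-trimethylcyclohexan-1-one ((−)-actinol) | O=C1[C@H](C)C[C@@H](O)CC1(C)C | starting material
15 | (4R,6R)-4-[(tert-butyldimethylsilyl)oxy]-2,2,6-trimethylcyclohexan-1-one | O=C1[C@H](C)C[C@@H](O[Si](C)(C)C(C)(C)C)CC1(C)C | intermediate
16 | (4R)-4-[(tert-butyldimethylsilyl)oxy]-2,6,6-trimethylcyclohex-1-en-1-yl trifluoromethanesulfonate | CC1=C(OS(=O)(=O)C(F)(F)F)C(C)(C)C[C@H](O[Si](C)(C)C(C)(C)C)C1 | intermediate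
17 | (E)-3-methylpent-2-en-4-yn-1-ol | C#C/C(C)=C/CO | starting material
18 | (2E)-5-{(4R)-4-[(tert-butyldimethylsilyl)oxy]-2,6,6-trimethylcyclohex-1-en-1-yl}-3-methylpent-2-en-4-yn-1-ol | CC1=C(C#C/C(C)=C/CO)C(C)(C)C[C@H](O[Si](C)(C)C(C)(C)C)C1 | intermediate
19 | tert-butyl{[(1R)-4-[(3E)-5-bromo-3-methylpent-3-en-1-yn-1-yl]-3,5,5-trimethylcyclohex-3-en-1-yl]oxy}dimethylsilane | CC1=C(C#C/C(C)=C/CBr)C(C)(C)C[C@H](O[Si](C)(C)C(C)(C)C)C1 | intermediate
20 | diethyl [(2E)-5-{(4R)-4-[(tert-butyldimethylsilyl)oxy]-2,6,6-trimethylcyclohex-1-en-1-yl}-3-methylpent-2-en-4-yn-1-yl]phosphonate | CC1=C(C#C/C(C)=C/CP(=O)(OCC)OCC)C(C)(C)C[C@H](O[Si](C)(C)C(C)(C)C)C1 | intermediate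
21 | (E)-3-methylpent-2-en-4-ynal | C#C/C(C)=C/C=O | intermediate
22 | (2E,4E)-5-methylhepta-2,4-dien-6-ynal | C#C/C(C)=C/C=C/C=O | intermediate
23 | tert-butyl(dimethyl){[(1R)-3,5,5-trimethyl-4-[(3E,5E,7E,9E)-3,10-dimethyldodeca-3,5,7,9-tetraene-1,11-diyn-1-yl]cyclohex-3-en-1-yl]oxy}silane | CC1=C(C#C/C(C)=C/C=C/C=C/C=C(C)/C#C)C(C)(C)C[C@H](O[Si](C)(C)C(C)(C)C)C1 | intermediate
24 | (1R)-3,5,5-trimethyl-4-[(3E,5E,7E,9E)-3,10-dimethyldodeca-3,5,7,9-tetraene-1,11-diyn-1-yl]cyclohex-3-en-1-ol | CC1=C(C#C/C(C)=C/C=C/C=C/C=C(C)/C#C)C(C)(C)C[C@H](O)C1 | intermediate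
25 | propiolic acid | C#CC(=O)O | starting material
26 | (E)-2,3-dibromoprop-2-enoic acid | OC(=O)/C(Br)=C\Br | intermediate
27 | (2E,6E,8E,10E,12E)-2-bromo-15-[(4R)-4-hydroxy-2,6,6-trimethylcyclohex-1-en-1-yl]-6,13-dimethylpentadeca-2,6,8,10,12-pentaene-4,14-diynoic acid | CC1=C(C#C/C(C)=C/C=C/C=C/C=C(C)/C#C/C=C(/Br)C(=O)O)C(C)(C)C[C@H](O)C1 | intermediate
28 | (5Z)-3-bromo-5-[(2E,4E,6E,8E)-11-[(4R)-4-hydroxy-2,6,6-trimethylcyclohex-1-en-1-yl]-2,9-dimethylundeca-2,4,6,8-tetraen-10-yn-1-ylidene]furan-2(5H)-one | CC1=C(C#C/C(C)=C/C=C/C=C/C=C(C)/C=C2C=C(Br)C(=O)O/2)C(C)(C)C[C@H](O)C1 | intermediate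
29 | CNP0163979.1, (5Z)-3-{(E)-2-[(1R,2R,4S)-1,2,4-trihydroxy-2,6,6-trimethylcyclohexyl]ethenyl}-5-[(2E,4E,6E,8E)-11-[(4R)-4-hydroxy-2,6,6-trimethylcyclohex-1-en-1-yl]-2,9-dimethylundeca-2,4,6,8-tetraen-10-yn-1-ylidene]furan-2(5H)-one | CC1=C(C#C/C(C)=C/C=C/C=C/C=C(C)/C=C2C=C(/C=C/[C@@]3(O)C(C)(C)C[C@H](O)C[C@@]3(C)O)C(=O)O/2)C(C)(C)C[C@H](O)C1 | target

Total step count: 21. Longest linear sequence: 10 steps (steps 1–9, then step 21); the ring B/polyene branch is 9 steps (10–14, 17, 18, 20, 21).

Steps most likely to fail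

Step 7. What may go wrong: ketal cleavage may outrun epoxide hydrolysis, and the freed ketone may then enolise and expel the C5 oxygen (β-elimination to a conjugated hydroxy enone); water may also open the epoxide at C6 instead of C5. Fallback (sets out from 10, returns to the route at 12): the order of events is changed so that no carbonyl is present when the epoxide is opened. Mild transketalisation of 10 (PPTS, wet acetone, rt) should give (1S,6S)-6-ethynyl-1,5,5-trimethyl-7-oxabicyclo[4.1.0]heptan-3-one F1 with the epoxide intact. Reduction of F1 (NaBH4, CeCl3, MeOH, −40 °C) should give (1S,3S,6S)-6-ethynyl-1,5,5-trimethyl-7-oxabicyclo[4.1.0]heptan-3-ol F2; its facial selectivity is not predictable, so any C3 epimer is separated and returned to F1 by Dess–Martin oxidation. Aqueous HClO4 in THF then opens the epoxide of F2 at C5 with inversion and gives 12 directly, so that 11 and step 8 are bypassed.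

Step 20. What may go wrong: loss of site-selectivity between the two C–Br bonds, 6-endo instead of 5-exo lactonisation, or a second coupling of the product bromide with the alkyne. Fallback (sets out from 24 and 26, returns at 28): coupling and ring closure are separated. 26 is esterified (MeOH, H2SO4 cat.) to methyl (E)-2,3-dibromoprop-2-enoate F3. Sonogashira coupling of 24 with F3 (PdCl2(PPh3)2, CuI, Et3N, THF, rt) at the β-bromide should give methyl (2E,6E,8E,10E,12E)-2-bromo-15-[(4R)-4-hydroxy-2,6,6-trimethylcyclohex-1-en-1-yl]-6,13-dimethylpentadeca-2,6,8,10,12-pentaene-4,14-diynoate F4. Saponification (LiOH, THF/H2O, 0 °C) gives acid 27, now isolated, which is cyclised with AgNO3 (cat.) in acetone in the 5-exo-dig mode to 28.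

Step 21. What may go wrong: slow transmetalation with protodestannylation or homocoupling of the stannane, and isomerisation or decomposition of the polyene butenolide during the long reaction. Fallback (sets out from 12, returns at 29): the tin-based coupling is replaced by a boron-based one. Copper-catalysed protoboration of 12 (B2pin2, CuCl, Xantphos, NaOtBu, MeOH, THF, rt) should give (1R,2R,4S)-2,6,6-trimethyl-1-[(E)-2-(4,4,5,5-tetramethyl-1,3,2-dioxaborolan-2-yl)ethenyl]cyclohexane-1,2,4-triol F5, which is joined to 28 by Suzuki–Miyaura coupling (Pd(dppf)Cl2, K3PO4, THF/H2O, rt) to give 29.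

Further compounds
F1 | step 7 | (1S,6S)-6-ethynyl-1,5,5-trimethyl-7-oxabicyclo[4.1.0]heptan-3-one | C#C[C@]12O[C@@]1(C)CC(=O)CC2(C)C
F2 | step 7 | (1S,3S,6S)-6-ethynyl-1,5,5-trimethyl-7-oxabicyclo[4.1.0]heptan-3-ol | C#C[C@]12O[C@@]1(C)C[C@@H](O)CC2(C)C
F3 | step 20 | methyl (E)-2,3-dibromoprop-2-enoate | COC(=O)/C(Br)=C\Br
F4 | step 20 | methyl (2E,6E,8E,10E,12E)-2-bromo-15-[(4R)-4-hydroxy-2,6,6-trimethylcyclohex-1-en-1-yl]-6,13-dimethylpentadeca-2,6,8,10,12-pentaene-4,14-diynoate | CC1=C(C#C/C(C)=C/C=C/C=C/C=C(C)/C#C/C=C(/Br)C(=O)OC)C(C)(C)C[C@H](O)C1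
F5 | step 21 | (1R,2R,4S)-2,6,6-trimethyl-1-[(E)-2-(4,4,5,5-tetramethyl-1,3,2-dioxaborolan-2-yl)ethenyl]cyclohexane-1,2,4-triol | CC1(C)OB(/C=C/[C@@]2(O)C(C)(C)C[C@H](O)C[C@@]2(C)O)OC1(C)C
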